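**Plan**
- Numbering: C1 = aryl-bearing CH, C2 = CH(CH2OH), C3 = C(CHO), C4 = alkene CH of ring B, C4a/C8a = fusion carbons of ring A, C9 = formyl carbon; ring C = pendant guaiacyl ring.
- Enabling feature: the C3=C4 styrene bond of ring B with the single carbon C9 on C3 is the oxidised form of the diene C4=C3–C9=CH2. That diene is the retron of an exo enyne ring closure between a vinyl group on C4a of ring A and a terminal alkyne C3≡C9 on C2.
- Cuts, in retrosynthetic order: C9=O back to C9=CH2; C3=C4 together with C9=CH2 (ring B); C3≡C9; C2–CH2O; C1–ring C; the enal C=C; the formyl and vinyl groups on ring A.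
- Forward: ring A is dressed from syringaldehyde (steps 1–5), ring C becomes a boronic acid (6–7), the chain C1–C2–C3≡C9 is built on ring A (8–11), ring B closes (12), C9 is trimmed to the aldehyde and the protecting groups fall (13–14).
- Stereochemistry: C1 from ligand-controlled rhodium-catalysed aryl transfer to the enal, C2 from amine-catalyst-controlled α-hydroxymethylation; two reagent-controlled events fix the trans relation, and no later step touches either centre.

Key step: step 12

Remark: the sense of induction in step 8 is assigned from the usual quadrant model of C2-symmetric diene–rhodium catalysts; should a first run show the opposite sense, the (1S,4S) ligand would be used with nothing else changed.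

**Step 1**
Reactants: 1 syringaldehyde (4-hydroxy-3,5-dimethoxybenzaldehyde)
Product: 2 3,5-dimethoxy-4-(methoxymethoxy)benzaldehyde
Conditions: MOMCl (1.5 equiv), i-Pr2NEt (2 equiv), CH2Cl2, 0 °C → rt
Reagents that add atoms: chloromethyl methyl ether, COCCl
Why: O-alkylation of the phenoxide with the reactive α-chloro ether (MOM protection) gives an acetal that should survive every basic, organometallic and oxidative step and fall in the final acid step.

**Step 2**
Reactants: 2 3,5-dimethoxy-4-(methoxymethoxy)benzaldehyde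
Product: 3 2-bromo-3,5-dimethoxy-4-(methoxymethoxy)benzaldehyde
Conditions: NBS (1.05 equiv), MeCN, rt → 50 °C, dark
Reagents that add atoms: N-bromosuccinimide, O=C1CCC(=O)N1Br
Why: Electrophilic aromatic bromination can only occur at the two equivalent free positions (ortho to one methoxy, para to the other), as with 3,4,5-trialkoxybenzaldehydes, and the acid-free medium spares the acetal.

**Step 3**
Reactants: 3 2-bromo-3,5-dimethoxy-4-(methoxymethoxy)benzaldehyde
Product: 4 2-bromo-1-ethenyl-3,5-dimethoxy-4-(methoxymethoxy)benzene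
Conditions: MePPh3Br (1.3 equiv), KOtBu (1.25 equiv), THF, 0 °C → rt
Reagents that add atoms: methyltriphenylphosphonium bromide, C[P+](c1ccccc1)(c1ccccc1)c1ccccc1.[Br-]
Why: Wittig methylenation of an aryl aldehyde with the non-stabilised ylide installs the future C4 vinyl group; aryl bromide and acetal are inert.

**Step 4**
Reactants: 4 2-bromo-1-ethenyl-3,5-dimethoxy-4-(methoxymethoxy)benzene
Product: 6 6-ethenyl-2,4-dimethoxy-3-(methoxymethoxy)benzaldehyde, via aryllithium 5 (not isolated)
Conditions: n-BuLi (1.05 equiv), THF, −78 °C, 15 min; DMF (3 equiv), −78 → 0 °C; aq. NH4Cl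
Reagents that add atoms: N,N-dimethylformamide, CN(C)C=O
Why: Bromine–lithium exchange at −78 °C is much faster than addition of n-BuLi to the styrene, and formylation of the aryllithium with DMF places the carbonyl carbon (future C1) next to the methoxy-bearing carbon.

**Step 5**
Reactants: 6 6-ethenyl-2,4-dimethoxy-3-(methoxymethoxy)benzaldehyde
Product: 7 (E)-3-[6-ethenyl-2,4-dimethoxy-3-(methoxymethoxy)phenyl]prop-2-enal
Conditions: Ph3P=CHCHO (1.2 equiv), toluene, 90 °C
Reagents that add atoms: (triphenylphosphoranylidene)acetaldehyde, O=CC=P(c1ccccc1)(c1ccccc1)c1ccccc1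
Why: Wittig reaction with the stabilised formyl ylide should give the E-enal, and with a small excess of ylide the less electrophilic enal product is not homologated further.

**Step 6**
Reactants: 8 4-bromo-2-methoxyphenol
Product: 9 4-bromo-2-methoxy-1-(methoxymethoxy)benzene
Conditions: MOMCl (1.5 equiv), i-Pr2NEt (2 equiv), CH2Cl2, 0 °C → rt
Reagents that add atoms: chloromethyl methyl ether, COCCl
Why: MOM protection of the phenol as in step 1, so that ring C and ring A carry the same acid-labile group.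

**Step 7**
Reactants: 9 4-bromo-2-methoxy-1-(methoxymethoxy)benzene
Product: 11 [3-methoxy-4-(methoxymethoxy)phenyl]boronic acid, via aryllithium 10 (not isolated)
Conditions: n-BuLi (1.1 equiv), THF, −78 °C; B(OiPr)3 (1.5 equiv), −78 °C → rt; sat. aq. NH4Cl
Reagents that add atoms: triisopropyl borate, CC(C)OB(OC(C)C)OC(C)C; water, O
Why: Bromine–lithium exchange, trapping with the borate and near-neutral hydrolysis is the standard arylboronic acid synthesis, and the NH4Cl work-up keeps the MOM ether.

**Step 8**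
Reactants: 7 (E)-3-[6-ethenyl-2,4-dimethoxy-3-(methoxymethoxy)phenyl]prop-2-enal; 11 [3-methoxy-4-(methoxymethoxy)phenyl]boronic acid (2 equiv)
Product: 12 (3S)-3-[6-ethenyl-2,4-dimethoxy-3-(methoxymethoxy)phenyl]-3-[3-methoxy-4-(methoxymethoxy)phenyl]propanal
Conditions: [RhCl(C2H4)2]2 (2.5 mol %), (1R,4R)-2,5-diphenylbicyclo[2.2.2]octa-2,5-diene (5.5 mol %), KOH (0.3 equiv), 1,4-dioxane/H2O 10:1, 30 °C
Reagents that add atoms: none
Why: Hayashi–Miyaura 1,4-addition to an enal (transmetallation to an aryl species of monovalent rhodium, insertion of the C=C bond, hydrolysis of the oxa-π-allyl complex), in which the diene ligand suppresses 1,2-addition and holds the formyl side of the bound alkene away from its phenyl group, so the aryl group should add to the Re face of C3 and set the 3S centre (future C1).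

**Step 9**
Reactants: 12 (3S)-3-[6-ethenyl-2,4-dimethoxy-3-(methoxymethoxy)phenyl]-3-[3-methoxy-4-(methoxymethoxy)phenyl]propanal
Product: 13 (2S,3S)-3-[6-ethenyl-2,4-dimethoxy-3-(methoxymethoxy)phenyl]-2-(hydroxymethyl)-3-[3-methoxy-4-(methoxymethoxy)phenyl]propanal
Conditions: (R)-2-[diphenyl(trimethylsilyloxy)methyl]pyrrolidine (20 mol %), 37 % aq. HCHO (3 equiv), pH 7 phosphate buffer, toluene, rt; extractive work-up, used crude
Reagents that add atoms: formaldehyde, C=O
Why: Enamine-catalysed α-hydroxymethylation (crossed aldol with formaldehyde), in which the diphenyl(silyloxy)methyl group of the (R)-catalyst shields one face of the E-enamine so that formaldehyde should add to the open face and set 2S (future C2) under catalyst control over the neighbouring centre.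

**Step 10**
Reactants: 13 (2S,3S)-3-[6-ethenyl-2,4-dimethoxy-3-(methoxymethoxy)phenyl]-2-(hydroxymethyl)-3-[3-methoxy-4-(methoxymethoxy)phenyl]propanal
Product: 14 (2S,3S)-2-{[tert-butyl(dimethyl)silyl]oxymethyl}-3-[6-ethenyl-2,4-dimethoxy-3-(methoxymethoxy)phenyl]-3-[3-methoxy-4-(methoxymethoxy)phenyl]propanal
Conditions: TBSCl (1.3 equiv), imidazole (2.5 equiv), CH2Cl2, 0 °C
Reagents that add atoms: tert-butyldimethylsilyl chloride, CC(C)(C)[Si](C)(C)Cl
Why: Silylation of the primary alcohol with a weak base at 0 °C blocks retro-aldol and dehydration pathways of the β-hydroxy aldehyde without enolising C2.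

**Step 11**
Reactants: 14 (2S,3S)-2-{[tert-butyl(dimethyl)silyl]oxymethyl}-3-[6-ethenyl-2,4-dimethoxy-3-(methoxymethoxy)phenyl]-3-[3-methoxy-4-(methoxymethoxy)phenyl]propanal
Product: 15 tert-butyl{[(2R,3S)-3-[6-ethenyl-2,4-dimethoxy-3-(methoxymethoxy)phenyl]-2-ethynyl-3-[3-methoxy-4-(methoxymethoxy)phenyl]propoxy]}dimethylsilane
Conditions: dimethyl (1-diazo-2-oxopropyl)phosphonate (1.5 equiv), K2CO3 (2 equiv), MeOH, 0 °C → rt
Reagents that add atoms: dimethyl (1-diazo-2-oxopropyl)phosphonate, CC(=O)C(=[N+]=[N-])P(=O)(OC)OC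
Why: Seyferth–Gilbert homologation with the Ohira–Bestmann reagent turns the formyl carbon into C3 and adds C9 under mild carbonate conditions that α-branched β-silyloxy aldehydes normally tolerate without epimerisation (the descriptor at C2 changes from S to R only because the priorities change).

**Step 12**
Reactants: 15 tert-butyl{[(2R,3S)-3-[6-ethenyl-2,4-dimethoxy-3-(methoxymethoxy)phenyl]-2-ethynyl-3-[3-methoxy-4-(methoxymethoxy)phenyl]propoxy]}dimethylsilane
Product: 16 tert-butyl{[(1S,2R)-3-ethenyl-6,8-dimethoxy-7-(methoxymethoxy)-1-[3-methoxy-4-(methoxymethoxy)phenyl]-1,2-dihydronaphthalen-2-yl]methoxy}dimethylsilane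
Conditions: RuCl2(=CHPh)(H2IMes)(PCy3) (second-generation Grubbs catalyst, 5–10 mol %), ethylene (1 atm), toluene (0.01 M), 80 °C
Reagents that add atoms: ethylene, C=C (its methylene ends up on C9 while the styrene CH2 leaves as ethylene, so 16 is an isomer of 15)
Why: The ruthenium methylidene is exchanged at the styrene for the C4 benzylidene, which adds across the terminal alkyne to a ruthenacyclobutene that opens to the vinylcarbene C4=C3–C9H=[Ru]; ethylene then releases the diene and regenerates the methylidene, and the sequence that starts at the alkyne converges on the same product. The closest known reaction type is ring-closing enyne metathesis of 1,7-enynes to 1-vinylcyclohexenes under ethylene. Ring B closes in the exo mode as a six-membered ring, with C3 in the ring and C9 left outside as the vinyl carbon. No stereocentre is formed, and C1 and C2 are sp3 carbons without acidic hydrogens that should keep their configuration. The step needs exo over endo closure and ring closure over alkyne oligomerisation; the terminal alkyne, the four-atom tether (C4a, C8a, C1, C2) held in place by ring A and the ethylene atmosphere secure both.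

**Step 13**
Reactants: 16 tert-butyl{[(1S,2R)-3-ethenyl-6,8-dimethoxy-7-(methoxymethoxy)-1-[3-methoxy-4-(methoxymethoxy)phenyl]-1,2-dihydronaphthalen-2-yl]methoxy}dimethylsilane
Product: 18 (1S,2R)-2-{[tert-butyl(dimethyl)silyl]oxymethyl}-6,8-dimethoxy-7-(methoxymethoxy)-1-[3-methoxy-4-(methoxymethoxy)phenyl]-1,2-dihydronaphthalene-3-carbaldehyde, via vicinal diol 17 (not isolated)
Conditions: OsO4 (2 mol %), NaIO4 (4 equiv), 2,6-dimethylpyridine (2 equiv), 1,4-dioxane/H2O 3:1, rt
Reagents that add atoms: osmium tetroxide, O=[Os](=O)(=O)=O (delivers the oxygen); sodium periodate, [Na+].[O-]I(=O)(=O)=O (terminal oxidant)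
Why: Lemieux–Johnson oxidation, in which OsO4 should attack the terminal, least hindered alkene of the diene (leaving the styrene conjugation intact) and periodate cleaves the diol to the C9 aldehyde, after which the ring alkene is part of an electron-poor enal and is not oxidised further.

**Step 14**
Reactants: 18 (1S,2R)-2-{[tert-butyl(dimethyl)silyl]oxymethyl}-6,8-dimethoxy-7-(methoxymethoxy)-1-[3-methoxy-4-(methoxymethoxy)phenyl]-1,2-dihydronaphthalene-3-carbaldehyde
Product: 19 (1S,2R)-7-hydroxy-1-(4-hydroxy-3-methoxyphenyl)-2-(hydroxymethyl)-6,8-dimethoxy-1,2-dihydronaphthalene-3-carbaldehyde (target, CNP0509591.1)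
Conditions: HCl (3 M in MeOH)/THF 1:1, 0 °C → rt, argon; then dilute aq. HCl/THF, 10 min
Reagents that add atoms: none
Why: Acid-catalysed acetal exchange removes both MOM groups and methanolysis removes the primary silyl ether in one operation, the brief aqueous acid returns any dimethyl acetal to the enal, and neither C1 nor C2 can enolise.

**Compound list**
1 | syringaldehyde (4-hydroxy-3,5-dimethoxybenzaldehyde) | COc1cc(C=O)cc(OC)c1O | starting material
2 | 3,5-dimethoxy-4-(methoxymethoxy)benzaldehyde | COCOc1c(OC)cc(C=O)cc1OC | intermediate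
3 | 2-bromo-3,5-dimethoxy-4-(methoxymethoxy)benzaldehyde | O=Cc1cc(OC)c(OCOC)c(OC)c1Br | intermediate
4 | 2-bromo-1-ethenyl-3,5-dimethoxy-4-(methoxymethoxy)benzene | C=Cc1cc(OC)c(OCOC)c(OC)c1Br | intermediate
5 | [6-ethenyl-2,4-dimethoxy-3-(methoxymethoxy)phenyl]lithium | [Li]c1c(C=C)cc(OC)c(OCOC)c1OC | intermediate
6 | 6-ethenyl-2,4-dimethoxy-3-(methoxymethoxy)benzaldehyde | C=Cc1cc(OC)c(OCOC)c(OC)c1C=O | intermediate
7 | (E)-3-[6-ethenyl-2,4-dimethoxy-3-(methoxymethoxy)phenyl]prop-2-enal | C=Cc1cc(OC)c(OCOC)c(OC)c1/C=C/C=O | intermediate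
8 | 4-bromo-2-methoxyphenol | COc1cc(Br)ccc1O | starting material
9 | 4-bromo-2-methoxy-1-(methoxymethoxy)benzene | COCOc1ccc(Br)cc1OC | intermediate
10 | [3-methoxy-4-(methoxymethoxy)phenyl]lithium | [Li]c1ccc(OCOC)c(OC)c1 | intermediate
11 | [3-methoxy-4-(methoxymethoxy)phenyl]boronic acid | COCOc1ccc(B(O)O)cc1OC | intermediate
12 | (3S)-3-[6-ethenyl-2,4-dimethoxy-3-(methoxymethoxy)phenyl]-3-[3-methoxy-4-(methoxymethoxy)phenyl]propanal | COc1cc([C@@H](c2c(C=C)cc(OC)c(OCOC)c2OC)CC=O)ccc1OCOC | intermediate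
13 | (2S,3S)-3-[6-ethenyl-2,4-dimethoxy-3-(methoxymethoxy)phenyl]-2-(hydroxymethyl)-3-[3-methoxy-4-(methoxymethoxy)phenyl]propanal | COc1cc([C@@H](c2c(C=C)cc(OC)c(OCOC)c2OC)[C@@H](CO)C=O)ccc1OCOC | intermediate
14 | (2S,3S)-2-{[tert-butyl(dimethyl)silyl]oxymethyl}-3-[6-ethenyl-2,4-dimethoxy-3-(methoxymethoxy)phenyl]-3-[3-methoxy-4-(methoxymethoxy)phenyl]propanal | COc1cc([C@@H](c2c(C=C)cc(OC)c(OCOC)c2OC)[C@@H](CO[Si](C)(C)C(C)(C)C)C=O)ccc1OCOC | intermediate
15 | tert-butyl{[(2R,3S)-3-[6-ethenyl-2,4-dimethoxy-3-(methoxymethoxy)phenyl]-2-ethynyl-3-[3-methoxy-4-(methoxymethoxy)phenyl]propoxy]}dimethylsilane | COc1cc([C@@H](c2c(C=C)cc(OC)c(OCOC)c2OC)[C@@H](CO[Si](C)(C)C(C)(C)C)C#C)ccc1OCOC | intermediate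
16 | tert-butyl{[(1S,2R)-3-ethenyl-6,8-dimethoxy-7-(methoxymethoxy)-1-[3-methoxy-4-(methoxymethoxy)phenyl]-1,2-dihydronaphthalen-2-yl]methoxy}dimethylsilane | COc1cc([C@H]2c3c(cc(OC)c(OCOC)c3OC)C=C(C=C)[C@@H]2CO[Si](C)(C)C(C)(C)C)ccc1OCOC | intermediate
17 | 1-[(1S,2R)-2-{[tert-butyl(dimethyl)silyl]oxymethyl}-6,8-dimethoxy-7-(methoxymethoxy)-1-[3-methoxy-4-(methoxymethoxy)phenyl]-1,2-dihydronaphthalen-3-yl]ethane-1,2-diol (either configuration at the carbinol carbon) | COc1cc([C@H]2c3c(cc(OC)c(OCOC)c3OC)C=C(C(O)CO)[C@@H]2CO[Si](C)(C)C(C)(C)C)ccc1OCOC | intermediate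
18 | (1S,2R)-2-{[tert-butyl(dimethyl)silyl]oxymethyl}-6,8-dimethoxy-7-(methoxymethoxy)-1-[3-methoxy-4-(methoxymethoxy)phenyl]-1,2-dihydronaphthalene-3-carbaldehyde | COc1cc([C@H]2c3c(cc(OC)c(OCOC)c3OC)C=C(C=O)[C@@H]2CO[Si](C)(C)C(C)(C)C)ccc1OCOC | intermediate
19 | (1S,2R)-7-hydroxy-1-(4-hydroxy-3-methoxyphenyl)-2-(hydroxymethyl)-6,8-dimethoxy-1,2-dihydronaphthalene-3-carbaldehyde | COc1cc([C@H]2c3c(cc(OC)c(O)c3OC)C=C(C=O)[C@@H]2CO)ccc1O | target

**Step count**
Total: 14 steps. Longest linear sequence: 12 steps (steps 1–5 and 8–14, from syringaldehyde).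

**Steps most likely to fail**

Step 8. Aryl transfer to the β-carbon, which carries a doubly ortho-substituted ring, may be slow, so that protodeboronation and 1,2-addition take over or facial discrimination drops. The fallback replaces catalyst control by an oxazolidinone auxiliary; it sets out from 6 and comes back at 12. Doebner–Knoevenagel condensation of 6 with malonic acid (pyridine, piperidine, 90 °C) would give (E)-3-[6-ethenyl-2,4-dimethoxy-3-(methoxymethoxy)phenyl]prop-2-enoic acid F1. Activation with t-BuCOCl/Et3N (THF, −20 °C) gives the mixed pivalic anhydride F2, which acylates (R)-4-phenyl-1,3-oxazolidin-2-one in the presence of LiCl to the N-enoyl imide F3. The arylmagnesium bromide F4 (from 9 and Mg turnings in THF) with CuBr·SMe2 in THF/Me2S at −40 → −10 °C should add to the chelated s-cis imide from the face opposite the phenyl group and give the (4R,3'S) adduct F5. LiBH4 in wet THF at 0 °C releases the (3S)-3,3-diarylpropan-1-ol F6 and the auxiliary, and Dess–Martin periodinane (NaHCO3, CH2Cl2) returns the sequence to 12.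

Step 9. The C2 configuration may erode, either through incomplete facial control on the crowded enamine or through enolisation and dehydration of the β-hydroxy aldehyde during work-up. The fallback replaces catalyst control by separation with recycling; it sets out from 13 (whatever its composition at C2) and comes back at 14. NaBH4 in MeOH at 0 °C would give the 2-[(S)-diarylmethyl]propane-1,3-diol F7, in which C2 is no longer a stereocentre. Monosilylation (NaH 1 equiv, TBSCl 1 equiv, THF) gives the two monosilyl ethers, the (2R,3S) alcohol F8 and the (2S,3S) alcohol F9, which are diastereomers and separable on silica. F9 is returned to F7 with Bu4NF, and F8 is oxidised with Dess–Martin periodinane (NaHCO3, CH2Cl2, 0 °C) to 14.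

Step 11. In K2CO3/MeOH the aldehyde may epimerise at C2 or lose the silyloxy group by β-elimination before it is consumed. The fallback is a base-free olefination followed by rearrangement (Corey–Fuchs); it sets out from 14 and comes back at 15. CBr4/PPh3 with 2,6-dimethylpyridine in CH2Cl2 at 0 °C would give the (3R,4S)-1,1-dibromoalkene F10. n-BuLi (2.1 equiv, THF, −78 °C) induces the Fritsch–Buttenberg–Wiechell rearrangement to the lithium acetylide F11, which on aqueous quench gives 15.

**Further compounds**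
F1 | step 8 | (E)-3-[6-ethenyl-2,4-dimethoxy-3-(methoxymethoxy)phenyl]prop-2-enoic acid | C=Cc1cc(OC)c(OCOC)c(OC)c1/C=C/C(=O)O
F2 | step 8 | (E)-3-[6-ethenyl-2,4-dimethoxy-3-(methoxymethoxy)phenyl]prop-2-enoic 2,2-dimethylpropanoic anhydride | C=Cc1cc(OC)c(OCOC)c(OC)c1/C=C/C(=O)OC(=O)C(C)(C)C
F3 | step 8 | (4R)-3-{(E)-3-[6-ethenyl-2,4-dimethoxy-3-(methoxymethoxy)phenyl]prop-2-enoyl}-4-phenyl-1,3-oxazolidin-2-one | C=Cc1cc(OC)c(OCOC)c(OC)c1/C=C/C(=O)N1C(=O)OC[C@H]1c1ccccc1
F4 | step 8 | [3-methoxy-4-(methoxymethoxy)phenyl]magnesium bromide | COCOc1ccc([Mg]Br)cc1OC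
F5 | step 8 | (4R)-3-{(3S)-3-[6-ethenyl-2,4-dimethoxy-3-(methoxymethoxy)phenyl]-3-[3-methoxy-4-(methoxymethoxy)phenyl]propanoyl}-4-phenyl-1,3-oxazolidin-2-one | COc1cc([C@@H](c2c(C=C)cc(OC)c(OCOC)c2OC)CC(=O)N3C(=O)OC[C@H]3c3ccccc3)ccc1OCOC
F6 | step 8 | (3S)-3-[6-ethenyl-2,4-dimethoxy-3-(methoxymethoxy)phenyl]-3-[3-methoxy-4-(methoxymethoxy)phenyl]propan-1-ol | COc1cc([C@@H](c2c(C=C)cc(OC)c(OCOC)c2OC)CCO)ccc1OCOC
F7 | step 9 | 2-{(S)-[6-ethenyl-2,4-dimethoxy-3-(methoxymethoxy)phenyl][3-methoxy-4-(methoxymethoxy)phenyl]methyl}propane-1,3-diol | COc1cc([C@@H](c2c(C=C)cc(OC)c(OCOC)c2OC)C(CO)CO)ccc1OCOC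
F8 | step 9 | (2R,3S)-2-{[tert-butyl(dimethyl)silyl]oxymethyl}-3-[6-ethenyl-2,4-dimethoxy-3-(methoxymethoxy)phenyl]-3-[3-methoxy-4-(methoxymethoxy)phenyl]propan-1-ol | COc1cc([C@@H](c2c(C=C)cc(OC)c(OCOC)c2OC)[C@@H](CO[Si](C)(C)C(C)(C)C)CO)ccc1OCOC
F9 | step 9 | (2S,3S)-2-{[tert-butyl(dimethyl)silyl]oxymethyl}-3-[6-ethenyl-2,4-dimethoxy-3-(methoxymethoxy)phenyl]-3-[3-methoxy-4-(methoxymethoxy)phenyl]propan-1-ol | COc1cc([C@@H](c2c(C=C)cc(OC)c(OCOC)c2OC)[C@H](CO[Si](C)(C)C(C)(C)C)CO)ccc1OCOC
F10 | step 11 | tert-butyl{[(2R,3S)-2-(2,2-dibromoethenyl)-3-[6-ethenyl-2,4-dimethoxy-3-(methoxymethoxy)phenyl]-3-[3-methoxy-4-(methoxymethoxy)phenyl]propoxy]}dimethylsilane | COc1cc([C@@H](c2c(C=C)cc(OC)c(OCOC)c2OC)[C@@H](CO[Si](C)(C)C(C)(C)C)C=C(Br)Br)ccc1OCOC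
F11 | step 11 | lithium acetylide of 15 | COc1cc([C@@H](c2c(C=C)cc(OC)c(OCOC)c2OC)[C@@H](CO[Si](C)(C)C(C)(C)C)C#C[Li])ccc1OCOC
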